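**Retrosynthetic overview**
- Feature: in the quinone ring (ring B: C1=O, C2–OH, C3–chain, C4=O, C5–N, C6–H) the chain-bearing C3 lies between the oxygenated C2 and the carbonyl C4, and C5/C6 carry no carbon. This is the 2-alkyl-3-alkoxyphenol pattern of a vinylketene–ynol ether benzannulation.
- Endgame: C5–N by amine conjugate addition and air reoxidation on ethoxyquinone 30; 30 by para-oxidation of phenol 29; the ethyl ether is cleaved last.
- Ring B is built in step 16 from terpenoid ynol ether 21 and cyclobutenone 24 (vinylketene [2+2], 4π opening, 6π closure).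
- 21 comes from allylic bromide 18 and lithiated ethoxyacetylene; the (E)-trisubstituted alkene comes from Zr-catalysed carboalumination of alkyne 15.
- Ring A is bought as cyclohexanone: quaternary centre by Pd-catalysed decarboxylative allylation (catalyst control), secondary methyl by SAMP-hydrazone methylation (auxiliary control), methylidene by Peterson olefination. Ring order: A (present from the start), then B (step 16).

Key step: step 16

Remark: LDA and Me3SiCH2Li are used as commercial solutions; cyclobutenone 24 is made fresh and handled as a cold solution.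

**Step 1**
Reactants: 1 cyclohexanone; 2 diallyl carbonate
Product: 3 prop-2-en-1-yl 2-oxocyclohexane-1-carboxylate (racemic)
Conditions: NaH, THF, reflux; aq. HCl work-up
Reagents that add atoms: none
Why: Claisen-type C-acylation of the ketone sodium enolate by the carbonate, driven by deprotonation of the β-keto ester formed.

**Step 2**
Reactants: 3 prop-2-en-1-yl 2-oxocyclohexane-1-carboxylate
Product: 4 prop-2-en-1-yl 1-methyl-2-oxocyclohexane-1-carboxylate (racemic)
Conditions: MeI, K2CO3, acetone, 50 °C
Reagents that add atoms: iodomethane, CI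
Why: C-alkylation of a stabilised β-keto ester enolate with a small electrophile; the racemic centre is erased in the next step.

**Step 3**
Reactants: 4 prop-2-en-1-yl 1-methyl-2-oxocyclohexane-1-carboxylate
Product: 5 (2R)-2-methyl-2-(prop-2-en-1-yl)cyclohexan-1-one
Conditions: Pd2(dba)3 (2.5 mol %), (R)-t-Bu-PHOX (6 mol %), THF, 25 °C
Reagents that add atoms: none
Why: Decarboxylative asymmetric Tsuji allylation: zerovalent palladium ionises the allyl ester, CO2 is lost, and the prochiral enolate recombines with the allyl fragment inside the chiral P,N-ligand sphere, so the quaternary centre is set by the catalyst; the (R)-ligand is taken because the (S)-ligand is the one associated with the (S)-ketone in this reaction class.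

**Step 4**
Reactants: 5 (2R)-2-methyl-2-(prop-2-en-1-yl)cyclohexan-1-one
Product: 6 (2S)-2-(methoxymethyl)-N-[(1E,2R)-2-methyl-2-(prop-2-en-1-yl)cyclohexylidene]pyrrolidin-1-amine
Conditions: SAMP (1.3 equiv), p-TsOH·H2O (cat.), cyclohexane, reflux, Dean–Stark
Reagents that add atoms: (S)-1-amino-2-(methoxymethyl)pyrrolidine (SAMP), COC[C@@H]1CCCN1N
Why: Hydrazone condensation with azeotropic removal of water; the amino group settles anti to the quaternary carbon, syn to the only enolisable position.

**Step 5**
Reactants: 6 SAMP hydrazone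
Product: 8 (2S)-N-[(2R,6R)-2,6-dimethyl-2-(prop-2-en-1-yl)cyclohexylidene]-2-(methoxymethyl)pyrrolidin-1-amine, via lithium azaenolate 7 (not isolated)
Conditions: LDA, THF, 0 °C; then MeI, −100 → −78 °C
Reagents that add atoms: iodomethane, CI
Why: SAMP-hydrazone alkylation: the chelated lithium azaenolate is methylated on the face set by the (S)-pyrrolidine, which for cyclohexanone hydrazones corresponds to the (R) α-centre; the neighbouring quaternary carbon carries two groups of similar size and should not override the auxiliary, and material from the minor enantiomer of 5 becomes a separable diastereomer.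

**Step 6**
Reactants: 8 methylated SAMP hydrazone
Product: 9 (2R,6R)-2,6-dimethyl-2-(prop-2-en-1-yl)cyclohexan-1-one
Conditions: sat. aq. oxalic acid, Et2O, 25 °C
Reagents that add atoms: water, O
Why: Two-phase acid hydrolysis of the hydrazone is mild enough not to enolise the new α-stereocentre, and the auxiliary is recovered from the aqueous phase.

**Step 7**
Reactants: 9 (2R,6R)-2,6-dimethyl-2-(prop-2-en-1-yl)cyclohexan-1-one
Product: 11 (1R,3R)-1,3-dimethyl-2-methylidene-1-(prop-2-en-1-yl)cyclohexane, via β-hydroxysilane 10 (not isolated)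
Conditions: Me3SiCH2Li, CeCl3, THF, −78 → 0 °C; aq. NH4Cl; crude 10, KH, THF, 25 °C
Reagents that add atoms: (trimethylsilyl)methyllithium, [Li]C[Si](C)(C)C
Why: Peterson olefination: the organocerium reagent adds to the hindered, enolisable ketone without epimerising C6, and syn-elimination of the potassium alkoxide gives the methylidene group regiospecifically; after this step the secondary stereocentre can no longer epimerise.

**Step 8**
Reactants: 11 (1R,3R)-1,3-dimethyl-2-methylidene-1-(prop-2-en-1-yl)cyclohexane
Product: 13 3-[(1R,3R)-1,3-dimethyl-2-methylidenecyclohexyl]propan-1-ol, via trialkylborane 12 (not isolated)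
Conditions: disiamylborane, (Sia)2BH (from BH3·THF and 2-methylbut-2-ene), THF, 0 °C; then NaOH, H2O2, 0 → 25 °C
Reagents that add atoms: hydrogen peroxide, OO
Why: Hydroboration–oxidation: the bulky dialkylborane should react with the monosubstituted allyl terminus much faster than with the 1,1-disubstituted methylidene flanked by a quaternary and a tertiary carbon, placing boron on the terminal carbon.

**Step 9**
Reactants: 13 3-[(1R,3R)-1,3-dimethyl-2-methylidenecyclohexyl]propan-1-ol
Product: 14 3-[(1R,3R)-1,3-dimethyl-2-methylidenecyclohexyl]propanal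
Conditions: DMP, NaHCO3, CH2Cl2, 0 → 25 °C
Reagents that add atoms: none
Why: Dess–Martin oxidation of a primary alcohol stops at the aldehyde under buffered conditions that leave the methylidene group untouched.

**Step 10**
Reactants: 14 3-[(1R,3R)-1,3-dimethyl-2-methylidenecyclohexyl]propanal
Product: 15 (1R,3R)-1-(but-3-yn-1-yl)-1,3-dimethyl-2-methylidenecyclohexane
Conditions: dimethyl (1-diazo-2-oxopropyl)phosphonate, K2CO3, MeOH, 0 → 25 °C
Reagents that add atoms: dimethyl (1-diazo-2-oxopropyl)phosphonate, CC(=O)C(=[N+]=[N-])P(=O)(OC)OC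
Why: Ohira–Bestmann homologation: the diazophosphonate anion made in the flask adds to the aldehyde and the derived alkylidene carbene rearranges to the terminal alkyne; no stereocentre is α to the aldehyde.

**Step 11**
Reactants: 15 (1R,3R)-1-(but-3-yn-1-yl)-1,3-dimethyl-2-methylidenecyclohexane
Product: 17 (2E)-5-[(1R,3R)-1,3-dimethyl-2-methylidenecyclohexyl]-3-methylpent-2-en-1-ol, via alkenyldimethylalane 16 (not isolated)
Conditions: Me3Al, Cp2ZrCl2 (0.25 equiv), CH2Cl2, 0 → 25 °C; then n-BuLi, THF, −78 → 0 °C; (CH2O)n, 25 °C; aq. HCl work-up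
Reagents that add atoms: trimethylaluminium, C[Al](C)C; formaldehyde (as paraformaldehyde), C=O
Why: Negishi zirconium-catalysed carboalumination: syn addition of Me–Al puts methyl on the internal alkyne carbon, and the alkenylalanate is hydroxymethylated with retention, fixing the (E)-trisubstituted alkene; the hindered 1,1-disubstituted alkene is inert under these conditions.

**Step 12**
Reactants: 17 (2E)-allylic alcohol
Product: 18 (1R,3R)-1-[(3E)-5-bromo-3-methylpent-3-en-1-yl]-1,3-dimethyl-2-methylidenecyclohexane
Conditions: CBr4, PPh3, CH2Cl2, 0 °C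
Reagents that add atoms: tetrabromomethane, BrC(Br)(Br)Br
Why: Appel bromination converts the primary allylic alcohol to the bromide under neutral conditions without allylic transposition.

**Step 13**
Reactants: 18 allylic bromide; 19 ethoxyethyne
Product: 21 (1R,3R)-1-[(3E)-7-ethoxy-3-methylhept-3-en-6-yn-1-yl]-1,3-dimethyl-2-methylidenecyclohexane, via lithium ethoxyacetylide 20 (not isolated)
Conditions: 19, n-BuLi, THF, −78 °C; then 18, HMPA, −78 → 0 °C
Reagents that add atoms: none
Why: SN2 alkylation of a lithium alkynide at a primary allylic bromide in THF/HMPA; low temperature and the absence of excess base protect the skipped enyne from isomerisation.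

**Step 14**
Reactants: 22 3-oxocyclobutane-1-carboxylic acid
Product: 23 3-bromocyclobutan-1-one
Conditions: HgO, Br2, MgSO4, CH2Cl2, reflux
Reagents that add atoms: bromine, BrBr
Why: Cristol–Firth variant of the Hunsdiecker reaction: the acyl hypobromite formed from the mercury carboxylate decarboxylates by a radical chain to the secondary bromide.

**Step 15**
Reactants: 23 3-bromocyclobutan-1-one
Product: 24 cyclobut-2-en-1-one
Conditions: n-Bu3N, 25 °C; vacuum transfer into a cold trap
Reagents that add atoms: none
Why: E1cB-type dehydrobromination of the β-bromo ketone by a hindered amine; the volatile enone is separated from the salt by vacuum transfer and kept cold in solution.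

**Step 16**
Reactants: 21 terpenoid 1-ethoxyalkyne; 24 cyclobut-2-en-1-one
Product: 29 3-ethoxy-2-[(2E)-5-[(1R,3R)-1,3-dimethyl-2-methylidenecyclohexyl]-3-methylpent-2-en-1-yl]phenol, via vinylketene 25 (not isolated), via vinylcyclobutenone 26 (not isolated), via dienylketene 27 (not isolated), via cyclohexadienone 28 (not isolated)
Conditions: 24 (1.5 equiv, two portions), toluene, sealed tube, 80 °C, then 110 °C; then K2CO3, MeOH, 25 °C
Reagents that add atoms: none
Why: Thermal 4π-electrocyclic opening of 24 gives vinylketene 25, which adds [2+2] to the electron-rich alkyne of 21 to give 26; 4π opening of 26 gives dienylketene 27, whose 6π-electrocyclisation gives 28, and tautomerisation gives the phenol. The closest known reaction type is the Danheiser benzannulation of cyclobutenones with alkoxyalkynes. The benzene ring is closed by the 6π-electrocyclisation, which joins the ketene carbon to the vinyl terminus in a six-membered closure; the other two new ring bonds (ketene carbon to the alkyl-bearing alkyne carbon, ketene α-carbon to the ethoxy-bearing alkyne carbon) come from the [2+2] step. No stereocentre is created, and the two centres of ring A are remote and untouched. The step needs the regiochemistry of the [2+2] addition, which the polarisation of the ynol ether secures: its nucleophilic alkyl-bearing carbon attacks the ketene carbonyl carbon, so the chain ends between the hydroxyl and the ethoxy group and the position para to the hydroxyl stays free. It also needs chemoselectivity: the unactivated terpenoid alkenes are poor ketene partners, and holding 80 °C until 21 is consumed keeps retro-ene loss of ethylene from the ethyl ynol ether slow; the carbonate wash cleaves any aryl ester formed from excess ketene.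

**Step 17**
Reactants: 29 3-ethoxy-2-alkylphenol
Product: 30 2-ethoxy-3-[(2E)-5-[(1R,3R)-1,3-dimethyl-2-methylidenecyclohexyl]-3-methylpent-2-en-1-yl]cyclohexa-2,5-diene-1,4-dione
Conditions: (KSO3)2NO, KH2PO4, acetone/H2O, 0 → 25 °C
Reagents that add atoms: potassium nitrosodisulfonate, [K+].[K+].[O]N(S(=O)(=O)[O-])S(=O)(=O)[O-]
Why: Teuber oxidation: the phenoxyl radical is trapped at the free para position by a second equivalent of the nitroxide, and loss of imidodisulfonate gives the para-quinone without touching the alkenes.

**Step 18**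
Reactants: 30 ethoxyquinone; 31 3-methylbutan-1-amine
Product: 33 2-ethoxy-3-[(2E)-5-[(1R,3R)-1,3-dimethyl-2-methylidenecyclohexyl]-3-methylpent-2-en-1-yl]-5-[(3-methylbutyl)amino]cyclohexa-2,5-diene-1,4-dione, via aminohydroquinone 32 (not isolated)
Conditions: 31 (1.1 equiv), EtOH, 0 → 25 °C, open to air
Reagents that add atoms: none
Why: Conjugate addition–reoxidation: the 2-ethoxy group is in vinylogous-ester conjugation with C4=O, so the amine should add at C5, β to the more electrophilic C1=O and para to the ethoxy carbon, and the aminohydroquinone is reoxidised by air; a near-stoichiometric amount of amine limits displacement of the ethoxy group.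

**Step 19**
Reactants: 33 amino ethoxyquinone
Product: 34 metachromin H
Conditions: KOH, EtOH/H2O, 25 °C; then dil. HCl to pH 3, 0 °C
Reagents that add atoms: potassium hydroxide, [K+].[OH-]
Why: Addition–elimination of hydroxide at C2 of the vinylogous ester, driven by formation of the delocalised hydroxyquinone anion; the vinylogous amide at C5 is much less electrophilic and should survive.

**Compound list**
1 | cyclohexanone | O=C1CCCCC1 | starting material
2 | diallyl carbonate | C=CCOC(=O)OCC=C | starting material
3 | prop-2-en-1-yl 2-oxocyclohexane-1-carboxylate (racemic) | O=C1CCCCC1C(=O)OCC=C | intermediate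
4 | prop-2-en-1-yl 1-methyl-2-oxocyclohexane-1-carboxylate (racemic) | CC1(C(=O)OCC=C)CCCCC1=O | intermediate
5 | (2R)-2-methyl-2-(prop-2-en-1-yl)cyclohexan-1-one | O=C1CCCC[C@]1(C)CC=C | intermediate
6 | (2S)-2-(methoxymethyl)-N-[(1E,2R)-2-methyl-2-(prop-2-en-1-yl)cyclohexylidene]pyrrolidin-1-amine | COC[C@@H]1CCCN1/N=C2\CCCC[C@]2(C)CC=C | intermediate
7 | lithium azaenolate of 6 (not isolated) | COC[C@@H]1CCCN1N([Li])C2=CCCC[C@]2(C)CC=C | intermediate
8 | (2S)-N-[(2R,6R)-2,6-dimethyl-2-(prop-2-en-1-yl)cyclohexylidene]-2-(methoxymethyl)pyrrolidin-1-amine | COC[C@@H]1CCCN1/N=C2\[C@H](C)CCC[C@]2(C)CC=C | intermediate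
9 | (2R,6R)-2,6-dimethyl-2-(prop-2-en-1-yl)cyclohexan-1-one | O=C1[C@H](C)CCC[C@]1(C)CC=C | intermediate
10 | (2R,6R)-2,6-dimethyl-2-(prop-2-en-1-yl)-1-[(trimethylsilyl)methyl]cyclohexan-1-ol, carbinol centre undefined (not isolated) | C[Si](C)(C)CC1(O)[C@H](C)CCC[C@]1(C)CC=C | intermediate
11 | (1R,3R)-1,3-dimethyl-2-methylidene-1-(prop-2-en-1-yl)cyclohexane | C=C1[C@H](C)CCC[C@]1(C)CC=C | intermediate
12 | {3-[(1S,3R)-1,3-dimethyl-2-methylidenecyclohexyl]propyl}bis(3-methylbutan-2-yl)borane (not isolated) | C=C1[C@H](C)CCC[C@]1(C)CCCB(C(C)C(C)C)C(C)C(C)C | intermediate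
13 | 3-[(1R,3R)-1,3-dimethyl-2-methylidenecyclohexyl]propan-1-ol | C=C1[C@H](C)CCC[C@]1(C)CCCO | intermediate
14 | 3-[(1R,3R)-1,3-dimethyl-2-methylidenecyclohexyl]propanal | C=C1[C@H](C)CCC[C@]1(C)CCC=O | intermediate
15 | (1R,3R)-1-(but-3-yn-1-yl)-1,3-dimethyl-2-methylidenecyclohexane | C=C1[C@H](C)CCC[C@]1(C)CCC#C | intermediate
16 | (E)-alkenyldimethylalane from 15 (not isolated) | C=C1[C@H](C)CCC[C@]1(C)CC/C(C)=C/[Al](C)C | intermediate
17 | (2E)-5-[(1R,3R)-1,3-dimethyl-2-methylidenecyclohexyl]-3-methylpent-2-en-1-ol | C=C1[C@H](C)CCC[C@]1(C)CC/C(C)=C/CO | intermediate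
18 | (1R,3R)-1-[(3E)-5-bromo-3-methylpent-3-en-1-yl]-1,3-dimethyl-2-methylidenecyclohexane | C=C1[C@H](C)CCC[C@]1(C)CC/C(C)=C/CBr | intermediate
19 | ethoxyethyne (ethoxyacetylene) | C#COCC | starting material
20 | lithium ethoxyacetylide (not isolated) | [Li]C#COCC | intermediate
21 | (1R,3R)-1-[(3E)-7-ethoxy-3-methylhept-3-en-6-yn-1-yl]-1,3-dimethyl-2-methylidenecyclohexane | C=C1[C@H](C)CCC[C@]1(C)CC/C(C)=C/CC#COCC | intermediate
22 | 3-oxocyclobutane-1-carboxylic acid | O=C1CC(C(=O)O)C1 | starting material
23 | 3-bromocyclobutan-1-one | O=C1CC(Br)C1 | intermediate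
24 | cyclobut-2-en-1-one | O=C1C=CC1 | intermediate
25 | buta-1,3-dien-1-one (vinylketene, not isolated) | C=CC=C=O | intermediate
26 | 4-ethenyl-3-ethoxy-2-[(2E)-5-[(1R,3R)-1,3-dimethyl-2-methylidenecyclohexyl]-3-methylpent-2-en-1-yl]cyclobut-2-en-1-one, C4 undefined (not isolated) | C=C1[C@H](C)CCC[C@]1(C)CC/C(C)=C/CC1=C(OCC)C(C=C)C1=O | intermediate
27 | dienylketene from ring opening of 26 (not isolated) | C=C1[C@H](C)CCC[C@]1(C)CC/C(C)=C/CC(=C=O)/C(OCC)=C\C=C | intermediate
28 | 3-ethoxy-2-[(2E)-5-[(1R,3R)-1,3-dimethyl-2-methylidenecyclohexyl]-3-methylpent-2-en-1-yl]cyclohexa-2,4-dien-1-one (not isolated) | C=C1[C@H](C)CCC[C@]1(C)CC/C(C)=C/CC1=C(OCC)C=CCC1=O | intermediate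
29 | 3-ethoxy-2-[(2E)-5-[(1R,3R)-1,3-dimethyl-2-methylidenecyclohexyl]-3-methylpent-2-en-1-yl]phenol | C=C1[C@H](C)CCC[C@]1(C)CC/C(C)=C/Cc1c(O)cccc1OCC | intermediate
30 | 2-ethoxy-3-[(2E)-5-[(1R,3R)-1,3-dimethyl-2-methylidenecyclohexyl]-3-methylpent-2-en-1-yl]cyclohexa-2,5-diene-1,4-dione | C=C1[C@H](C)CCC[C@]1(C)CC/C(C)=C/CC1=C(OCC)C(=O)C=CC1=O | intermediate
31 | 3-methylbutan-1-amine (isopentylamine) | CC(C)CCN | starting material
32 | aminohydroquinone from addition of 31 to 30 (not isolated) | C=C1[C@H](C)CCC[C@]1(C)CC/C(C)=C/Cc1c(O)c(NCCC(C)C)cc(O)c1OCC | intermediate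
33 | 2-ethoxy-3-[(2E)-5-[(1R,3R)-1,3-dimethyl-2-methylidenecyclohexyl]-3-methylpent-2-en-1-yl]-5-[(3-methylbutyl)amino]cyclohexa-2,5-diene-1,4-dione | C=C1[C@H](C)CCC[C@]1(C)CC/C(C)=C/CC1=C(OCC)C(=O)C=C(NCCC(C)C)C1=O | intermediate
34 | metachromin H, 2-hydroxy-3-[(2E)-5-[(1R,3R)-1,3-dimethyl-2-methylidenecyclohexyl]-3-methylpent-2-en-1-yl]-5-[(3-methylbutyl)amino]cyclohexa-2,5-diene-1,4-dione | C=C1[C@H](C)CCC[C@]1(C)CC/C(C)=C/CC1=C(O)C(=O)C=C(NCCC(C)C)C1=O | target

**Step count**
Total: 19 steps. Longest linear sequence: 17 steps (steps 1–13 and 16–19); steps 14–15 are the convergent branch to cyclobutenone.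

**Steps most likely to fail**

Step 16. Retro-ene loss of ethylene from the ethyl ynol ether and oligomerisation of the vinylketene may outrun the [2+2] capture, so that little phenol forms. The fallback builds the arene from a resorcinol derivative by directed ortho-metalation; it sets out from bromide 18 and returns at phenol 29. 3-Ethoxyphenol is protected with MOMCl and i-Pr2NEt to 1-ethoxy-3-(methoxymethoxy)benzene F1. Lithiation with n-BuLi in THF at 0 °C should occur at C2 between the two oxygen groups. Transmetalation with CuBr·SMe2 and alkylation with 18 at −78 → 0 °C should give 2-[(2E)-5-[(1R,3R)-1,3-dimethyl-2-methylidenecyclohexyl]-3-methylpent-2-en-1-yl]-1-ethoxy-3-(methoxymethoxy)benzene F2. Catalytic HCl in MeOH at 25 °C should then remove the acetal and deliver 29.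

Step 18. The amine may attack the ethoxy-bearing carbon by addition–elimination, or add a second time, so that regiocontrol is lost. The fallback reverses the order of the last two operations; it sets out from quinone 30 and returns at target 34. Hydrolysis of 30 with KOH in EtOH/H2O, then acidification, should give 2-hydroxy-3-[(2E)-5-[(1R,3R)-1,3-dimethyl-2-methylidenecyclohexyl]-3-methylpent-2-en-1-yl]cyclohexa-2,5-diene-1,4-dione F3. Its oxygen cannot be displaced once ionised, and it should direct 31 (EtOH, air) to the carbon para to it, giving 34 directly.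

Step 13. Attack at the more substituted allylic terminus, or base-induced isomerisation of the skipped enyne, may compete with direct displacement. The fallback is a palladium-catalysed coupling; it sets out from 18 and 19 and returns at ynol ether 21. Lithium ethoxyacetylide 20 is quenched with Bu3SnCl to tributyl(ethoxyethynyl)stannane F4. Stille coupling of F4 with 18 (Pd(PPh3)4, THF, 50 °C) proceeds through a π-allyl complex of divalent palladium, which should couple at the less hindered terminus under neutral conditions and give 21.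

**Further compounds**
F1 | step 16 | 1-ethoxy-3-(methoxymethoxy)benzene | CCOc1cccc(OCOC)c1
F2 | step 16 | 2-[(2E)-5-[(1R,3R)-1,3-dimethyl-2-methylidenecyclohexyl]-3-methylpent-2-en-1-yl]-1-ethoxy-3-(methoxymethoxy)benzene | C=C1[C@H](C)CCC[C@]1(C)CC/C(C)=C/Cc1c(OCOC)cccc1OCC
F3 | step 18 | 2-hydroxy-3-[(2E)-5-[(1R,3R)-1,3-dimethyl-2-methylidenecyclohexyl]-3-methylpent-2-en-1-yl]cyclohexa-2,5-diene-1,4-dione | C=C1[C@H](C)CCC[C@]1(C)CC/C(C)=C/CC1=C(O)C(=O)C=CC1=O
F4 | step 13 | tributyl(ethoxyethynyl)stannane | CCCC[Sn](CCCC)(CCCC)C#COCC
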